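**Plan**

1. Retrosynthetic cuts, in order: quinone back to its hydroquinone; the amidine C–N bond between the imidazole 2-NH and C4 of the methylimidazolidinetrione ring; the carbocycle at C1–C6 and C4–C5, back to dimethyl squarate and a 2-metallated 3-(imidazol-5-yl)propene; the imidazole, back to an α-(methylamino)ketone and cyanamide; the ketone C–C bond, back to a Weinreb amide and 4-methoxybenzyl Grignard.
2. Forward order: amino acid → ketone chain → imidazole ring → N-masking → vinyllithium adds to squarate (temporary four-membered ring) → thermal ring expansion closes the six-membered carbocycle, the last ring formed → unmask NH2 → attach the purchased imidazolidinetrione ring → oxidise to the quinone.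
3. Enabling feature: quinone atoms C1(=O)–C2(OMe)=C3(OMe)–C4(=O) are the four carbons of dimethyl squarate, and C5 (bearing CH2-imidazole) with C6–H is a 1,1-disubstituted vinyl group. The strained 4-hydroxy-4-vinylcyclobutenone opens with OH outward and vinyl inward, so the dienylketene can only close to the 2,3-dimethoxy-5-alkylhydroquinone.
4. Stereochemistry: the target has no stereocentre. The amino-acid centre is erased when the imidazole forms, and the carbinol centre of the squarate adduct is erased in the ring expansion.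

Key step: step 7

Remark: naamidine F has no stereogenic element, so the compound asked for is achiral and no step needs to control configuration; the (S) centre of compound 1 is only a passenger.

**Step 1**
Reactants: 1 (S)-4-bromo-2-[(tert-butoxycarbonyl)amino]pent-4-enoic acid
Product: 2 (S)-4-bromo-2-[(tert-butoxycarbonyl)(methyl)amino]pent-4-enoic acid
Conditions: NaH (3 equiv), MeI (excess), THF, 0 °C → rt; 1 M HCl work-up
Reagents that add atoms: iodomethane CI
Why: N-methylation of a Boc-amino acid through its dianion, where in THF the sodium carboxylate is not esterified and only nitrogen is alkylated; the vinyl bromide is inert.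

**Step 2**
Reactants: 2 (S)-4-bromo-2-[(tert-butoxycarbonyl)(methyl)amino]pent-4-enoic acid
Product: 3 tert-butyl (S)-{4-bromo-1-[methoxy(methyl)amino]-1-oxopent-4-en-2-yl}(methyl)carbamate
Conditions: MeNHOMe·HCl, EDC·HCl, HOBt, N-methylmorpholine, CH2Cl2, 0 °C → rt
Reagents that add atoms: N,O-dimethylhydroxylamine hydrochloride CNOC.Cl
Why: carbodiimide/HOBt amide coupling gives the Weinreb amide, which stops the next organometallic addition at the ketone.

**Step 3**
Reactants: 3 tert-butyl (S)-{4-bromo-1-[methoxy(methyl)amino]-1-oxopent-4-en-2-yl}(methyl)carbamate; 4 (4-methoxybenzyl)magnesium chloride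
Product: 5 tert-butyl (S)-[5-bromo-1-(4-methoxyphenyl)-2-oxohex-5-en-3-yl](methyl)carbamate
Conditions: 4 (2 equiv, THF solution), THF, −10 → 0 °C; aq. NH4Cl
Reagents that add atoms: none
Why: Weinreb ketone synthesis, in which the chelated magnesium tetrahedral intermediate prevents over-addition, the N-methyl carbamate has no N–H to consume reagent, and vinyl bromides do not exchange with Grignard reagents at 0 °C.

**Step 4**
Reactants: 5 tert-butyl (S)-[5-bromo-1-(4-methoxyphenyl)-2-oxohex-5-en-3-yl](methyl)carbamate; 6 cyanamide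
Product: 8 5-(2-bromoprop-2-en-1-yl)-4-(4-methoxybenzyl)-1-methyl-1H-imidazol-2-amine, via aminoketone trifluoroacetate 7 (not isolated)
Conditions: TFA/CH2Cl2, 0 °C → rt, evaporate; then 6 (5 equiv), EtOH/H2O, pH 4.5, 95 °C
Reagents that add atoms: none
Why: Boc cleavage followed by a Marckwald-type condensation, in which the secondary amine adds to cyanamide and the guanidine NH2 condenses with the ketone; aromatisation by loss of water places N1-Me next to the bromoallyl-bearing C5 and the anisylmethyl group at C4, and erases the stereocentre.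

**Step 5**
Reactants: 8 5-(2-bromoprop-2-en-1-yl)-4-(4-methoxybenzyl)-1-methyl-1H-imidazol-2-amine
Product: 9 (E)-N'-[5-(2-bromoprop-2-en-1-yl)-4-(4-methoxybenzyl)-1-methyl-1H-imidazol-2-yl]-N,N-dimethylformimidamide
Conditions: Me2NCH(OMe)2 (2 equiv), PhMe, 80 °C
Reagents that add atoms: N,N-dimethylformamide dimethyl acetal COC(OC)N(C)C
Why: amidine formation masks both N–H bonds as an aprotic N,N-dimethylformamidine, a group of the kind used to carry amino-heteroarenes through halogen–lithium exchange at −78 °C.

**Step 6**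
Reactants: 9 (E)-N'-[5-(2-bromoprop-2-en-1-yl)-4-(4-methoxybenzyl)-1-methyl-1H-imidazol-2-yl]-N,N-dimethylformimidamide; 10 dimethyl squarate
Product: 12 4-{3-[2-{[(E)-(dimethylamino)methylidene]amino}-4-(4-methoxybenzyl)-1-methyl-1H-imidazol-5-yl]prop-1-en-2-yl}-4-hydroxy-2,3-dimethoxycyclobut-2-en-1-one (racemic), via vinyllithium 11 (not isolated)
Conditions: t-BuLi (2.1 equiv), THF, −78 °C, 10 min; cannulate into 10 (1.3 equiv), THF, −78 °C; sat. aq. NH4Cl at −78 °C
Reagents that add atoms: none
Why: bromine–lithium exchange of a 2-bromo-1-alkene (the second equivalent of t-BuLi destroys t-BuBr) and 1,2-addition of the vinyllithium to one carbonyl of the squarate, the standard entry to 4-alkenyl-4-hydroxycyclobutenones; the carbinol centre forms racemic and is lost in step 7.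

**Step 7**
Reactants: 12 4-{3-[2-{[(E)-(dimethylamino)methylidene]amino}-4-(4-methoxybenzyl)-1-methyl-1H-imidazol-5-yl]prop-1-en-2-yl}-4-hydroxy-2,3-dimethoxycyclobut-2-en-1-one
Product: 15 (E)-N'-{5-[(2,5-dihydroxy-3,4-dimethoxyphenyl)methyl]-4-(4-methoxybenzyl)-1-methyl-1H-imidazol-2-yl}-N,N-dimethylformimidamide, via dienylketene 13 (not isolated), via cyclohexadienone 14 (not isolated)
Conditions: PhMe (0.01 M, degassed), 110 °C, Ar
Reagents that add atoms: none
Why: Heating should open the cyclobutenone by 4π-conrotatory cleavage of the C1–C4 bond, driven by release of four-ring strain, to dienylketene 13; the donor 4-hydroxyl rotates outward, which forces the propen-2-yl group inward and places its terminal CH2 next to the ketene carbon. A 6π-disrotatory electrocyclisation (ketene carbon to vinyl CH2) then closes the six-membered ring as cyclohexadienone 14, and enolisation gives the aromatic hydroquinone 15. The closest known reaction type is the Moore-type thermal ring expansion of 4-alkenyl-4-hydroxycyclobutenones made from squarate esters, for example the 2-propenyl adduct of dimethyl squarate going to 2,3-dimethoxy-5-methylhydroquinone. The one ring formed is closed by 6π electrocyclisation; no stereocentre is created and the carbinol centre of 12 is destroyed. The selectivities needed are inward rotation of the alkenyl group (secured by the 4-OH), regiochemistry (fixed by connectivity, so the imidazolylmethyl carbon ends up next to the former carbinol carbon and the ring CH next to the former ketene carbon), and ring closure before the ketene is captured by basic nitrogen (secured by high dilution and by the amidine mask, which leaves no N–H).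

**Step 8**
Reactants: 15 (E)-N'-{5-[(2,5-dihydroxy-3,4-dimethoxyphenyl)methyl]-4-(4-methoxybenzyl)-1-methyl-1H-imidazol-2-yl}-N,N-dimethylformimidamide
Product: 16 2-{[2-amino-4-(4-methoxybenzyl)-1-methyl-1H-imidazol-5-yl]methyl}-5,6-dimethoxybenzene-1,4-diol
Conditions: 2 M aq. HCl/1,4-dioxane (degassed), 70 °C, Ar; then aq. NaHCO3 to pH 8 under Ar; used at once
Reagents that add atoms: none
Why: acid hydrolysis of the N,N-dimethylformamidine should release the 2-amino group, while the protonated aminoimidazole, the aryl methyl ethers and the hydroquinone are stable to hot dilute acid in the absence of air.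

**Step 9**
Reactants: 16 2-{[2-amino-4-(4-methoxybenzyl)-1-methyl-1H-imidazol-5-yl]methyl}-5,6-dimethoxybenzene-1,4-diol; 17 1-methylimidazolidine-2,4,5-trione (1-methylparabanic acid)
Product: 20 4-{[5-(2,5-dihydroxy-3,4-dimethoxybenzyl)-4-(4-methoxybenzyl)-1-methyl-1H-imidazol-2-yl]amino}-1-methyl-1H-imidazole-2,5-dione, via silyl imidate 18 (not isolated), via bis-trimethylsilyl ether 19 (not isolated)
Conditions: 17, BSA (excess), MeCN, rt; then 16, PhMe, 100 °C, Ar; then THF/aq. citric acid, 0 °C
Reagents that add atoms: none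
Why: silyl-imidate condensation, in which BSA activates 17 at C4 (the carbonyl flanked by N–H and C5=O), the exocyclic amino group adds there and trimethylsilanol is lost to give the conjugated amidine; the phenols are silylated only transiently and are freed on work-up.

**Step 10**
Reactants: 20 4-{[5-(2,5-dihydroxy-3,4-dimethoxybenzyl)-4-(4-methoxybenzyl)-1-methyl-1H-imidazol-2-yl]amino}-1-methyl-1H-imidazole-2,5-dione
Product: 21 naamidine F
Conditions: Ag2O (3 equiv), Na2SO4, CH2Cl2, rt, dark
Reagents that add atoms: none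
Why: two-electron oxidation of the electron-rich 2,3-dimethoxy-5-alkylhydroquinone to the p-quinone by silver(I) oxide, mild enough to leave the aminoimidazole amidine and the anisole untouched.

**Compound list**

1 | (S)-4-bromo-2-[(tert-butoxycarbonyl)amino]pent-4-enoic acid | CC(C)(C)OC(=O)N[C@@H](CC(Br)=C)C(=O)O | starting material
2 | (S)-4-bromo-2-[(tert-butoxycarbonyl)(methyl)amino]pent-4-enoic acid | CN(C(=O)OC(C)(C)C)[C@@H](CC(Br)=C)C(=O)O | intermediate
3 | tert-butyl (S)-{4-bromo-1-[methoxy(methyl)amino]-1-oxopent-4-en-2-yl}(methyl)carbamate | CN(C(=O)OC(C)(C)C)[C@@H](CC(Br)=C)C(=O)N(C)OC | intermediate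
4 | (4-methoxybenzyl)magnesium chloride | COc1ccc(C[Mg]Cl)cc1 | starting material
5 | tert-butyl (S)-[5-bromo-1-(4-methoxyphenyl)-2-oxohex-5-en-3-yl](methyl)carbamate | CN(C(=O)OC(C)(C)C)[C@@H](CC(Br)=C)C(=O)Cc1ccc(OC)cc1 | intermediate
6 | cyanamide | NC#N | starting material
7 | 5-bromo-1-(4-methoxyphenyl)-3-(methylamino)hex-5-en-2-one trifluoroacetate (not isolated; configuration immaterial) | CN[C@@H](CC(Br)=C)C(=O)Cc1ccc(OC)cc1.OC(=O)C(F)(F)F | intermediate
8 | 5-(2-bromoprop-2-en-1-yl)-4-(4-methoxybenzyl)-1-methyl-1H-imidazol-2-amine | Cn1c(N)nc(Cc2ccc(OC)cc2)c1CC(Br)=C | intermediate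
9 | (E)-N'-[5-(2-bromoprop-2-en-1-yl)-4-(4-methoxybenzyl)-1-methyl-1H-imidazol-2-yl]-N,N-dimethylformimidamide | Cn1c(/N=C/N(C)C)nc(Cc2ccc(OC)cc2)c1CC(Br)=C | intermediate
10 | dimethyl squarate (3,4-dimethoxycyclobut-3-ene-1,2-dione) | COC1=C(OC)C(=O)C1=O | starting material
11 | vinyllithium from 9 (not isolated) | [Li]C(=C)Cc1c(Cc2ccc(OC)cc2)nc(/N=C/N(C)C)n1C | intermediate
12 | 4-hydroxy-2,3-dimethoxy-4-(3-imidazolylprop-1-en-2-yl)cyclobut-2-en-1-one, amidine-masked (racemic) | COC1=C(OC)C(O)(C(=C)Cc2c(Cc3ccc(OC)cc3)nc(/N=C/N(C)C)n2C)C1=O | intermediate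
13 | (Z)-dienylketene from ring opening of 12 (not isolated) | O=C=C(OC)/C(OC)=C(O)\C(=C)Cc1c(Cc2ccc(OC)cc2)nc(/N=C/N(C)C)n1C | intermediate
14 | 4-hydroxy-2,3-dimethoxy-5-(imidazolylmethyl)cyclohexa-2,4-dien-1-one, amidine-masked (not isolated) | O=C1CC(Cc2c(Cc3ccc(OC)cc3)nc(/N=C/N(C)C)n2C)=C(O)C(OC)=C1OC | intermediate
15 | (E)-N'-{5-[(2,5-dihydroxy-3,4-dimethoxyphenyl)methyl]-4-(4-methoxybenzyl)-1-methyl-1H-imidazol-2-yl}-N,N-dimethylformimidamide | COc1c(O)cc(Cc2c(Cc3ccc(OC)cc3)nc(/N=C/N(C)C)n2C)c(O)c1OC | intermediate
16 | 2-{[2-amino-4-(4-methoxybenzyl)-1-methyl-1H-imidazol-5-yl]methyl}-5,6-dimethoxybenzene-1,4-diol | COc1c(O)cc(Cc2c(Cc3ccc(OC)cc3)nc(N)n2C)c(O)c1OC | intermediate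
17 | 1-methylimidazolidine-2,4,5-trione (1-methylparabanic acid) | CN1C(=O)NC(=O)C1=O | starting material
18 | 1-methyl-4-(trimethylsilyloxy)-1H-imidazole-2,5-dione (not isolated) | CN1C(=O)N=C(O[Si](C)(C)C)C1=O | intermediate
19 | bis(trimethylsilyl) ether of 20 (not isolated) | COc1c(O[Si](C)(C)C)cc(Cc2c(Cc3ccc(OC)cc3)nc(NC3=NC(=O)N(C)C3=O)n2C)c(O[Si](C)(C)C)c1OC | intermediate
20 | 4-{[5-(2,5-dihydroxy-3,4-dimethoxybenzyl)-4-(4-methoxybenzyl)-1-methyl-1H-imidazol-2-yl]amino}-1-methyl-1H-imidazole-2,5-dione | COc1c(O)cc(Cc2c(Cc3ccc(OC)cc3)nc(NC3=NC(=O)N(C)C3=O)n2C)c(O)c1OC | intermediate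
21 | naamidine F | COC1=C(OC)C(=O)C(Cc2c(Cc3ccc(OC)cc3)nc(NC3=NC(=O)N(C)C3=O)n2C)=CC1=O | target

**Step count and risks**

Total steps: 10. Longest linear sequence: 10 steps, from 1.

Steps most likely to fail:

1. Step 6. The vinyllithium may be quenched by proton transfer from the doubly activated methylene groups of a second molecule, or t-BuLi may add to the amidine C=N before exchange is complete. The fallback sets out from 9 and rejoins at 15. Fluoride-mediated dehydrobromination (TBAF·3H2O, DMF, 60 °C) should convert the 2-bromoallyl group into the terminal alkyne, the propargylimidazole amidine F1. Deprotonation (LiHMDS or n-BuLi, 1.0 equiv, THF, −78 °C) should give the far less basic lithium acetylide F2, which should add to 10 to give the 4-alkynyl-4-hydroxycyclobutenone F3. Thermolysis (PhMe, 110 °C) should then follow the Moore cyclization path (ring opening to an enynylketene, closure to a diradical, hydrogen shift) and give the quinone amidine F4 directly. Reduction with aqueous Na2S2O4 should give 15. This fallback also replaces the dienylketene closure of step 7 by a different ring-forming event.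

2. Step 9. Adventitious oxidation of the free aminohydroquinone to its quinone, followed by attack of the 2-amino group on the methoxyquinone, or incomplete silylation leading to O-acylation of the phenols. The fallback sets out from 15 and rejoins at 20. Durable protection (TIPSOTf, 2,6-lutidine, CH2Cl2) should give the bis(triisopropylsilyl) ether amidine F5. The same acid hydrolysis as in step 8 should give the air-stable bis(triisopropylsilyl) ether amine F6. Condensation with 18 (from 17 and BSA, PhMe, 100 °C) should give the bis(triisopropylsilyl) ether of the coupled product F7. TBAF/AcOH (THF, 0 °C) should then give 20 just before the oxidation.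

3. Step 4. Self-condensation or air oxidation of the free α-aminoketone at pH 4.5 and 95 °C, and slow addition of the hindered secondary amine to cyanamide. The fallback sets out from 5 and rejoins at 8. After Boc cleavage (TFA) the amine salt 7 is guanylated with N,N'-di-Boc-N''-triflylguanidine (Et3N, CH2Cl2) to give the bis-Boc guanidino ketone F8. Treatment with TFA/CH2Cl2 and then warming in EtOH/AcOH should remove both Boc groups and cyclodehydrate to 8.

**Further compounds**

F1 | step 6 | (E)-N,N-dimethyl-N'-[4-(4-methoxybenzyl)-1-methyl-5-(prop-2-yn-1-yl)-1H-imidazol-2-yl]formimidamide | C#CCc1c(Cc2ccc(OC)cc2)nc(/N=C/N(C)C)n1C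
F2 | step 6 | lithium acetylide of F1 | [Li]C#CCc1c(Cc2ccc(OC)cc2)nc(/N=C/N(C)C)n1C
F3 | step 6 | 4-hydroxy-2,3-dimethoxy-4-(3-imidazolylprop-1-yn-1-yl)cyclobut-2-en-1-one, amidine-masked (racemic) | COC1=C(OC)C(O)(C#CCc2c(Cc3ccc(OC)cc3)nc(/N=C/N(C)C)n2C)C1=O
F4 | step 6 | 2,3-dimethoxy-5-(imidazolylmethyl)-1,4-benzoquinone, amidine-masked | COC1=C(OC)C(=O)C(Cc2c(Cc3ccc(OC)cc3)nc(/N=C/N(C)C)n2C)=CC1=O
F5 | step 9 | bis(triisopropylsilyl) ether of 15 | COc1c(O[Si](C(C)C)(C(C)C)C(C)C)cc(Cc2c(Cc3ccc(OC)cc3)nc(/N=C/N(C)C)n2C)c(O[Si](C(C)C)(C(C)C)C(C)C)c1OC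
F6 | step 9 | bis(triisopropylsilyl) ether of 16 | COc1c(O[Si](C(C)C)(C(C)C)C(C)C)cc(Cc2c(Cc3ccc(OC)cc3)nc(N)n2C)c(O[Si](C(C)C)(C(C)C)C(C)C)c1OC
F7 | step 9 | bis(triisopropylsilyl) ether of 20 | COc1c(O[Si](C(C)C)(C(C)C)C(C)C)cc(Cc2c(Cc3ccc(OC)cc3)nc(NC3=NC(=O)N(C)C3=O)n2C)c(O[Si](C(C)C)(C(C)C)C(C)C)c1OC
F8 | step 4 | N,N'-di-Boc guanidine of the aminoketone (configuration immaterial) | CN(C(=NC(=O)OC(C)(C)C)NC(=O)OC(C)(C)C)[C@@H](CC(Br)=C)C(=O)Cc1ccc(OC)cc1
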